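## Retrosynthetic overview

1. The target is all-E (3R,6'R)-7,8-didehydro-β,ε-caroten-3-ol (crocoxanthin; carotenoid numbering, primed locants for the ε end). Cutting C11'=C12' and C11=C12 (two Wittig reactions) gives an ε-C15 phosphonium salt, the C10 trienedial and an acetylenic hydroxy-C15 phosphonium salt made from (4R,6R)-actinol by enol triflate formation and Sonogashira coupling.
2. In the ε end, the C6'–H stereocentre and the skipped C4'=C5' alkene are traced back to a 4'-hydroxy-β ring. A reductive 1,3-transposition relays chirality from C4' to C6' and deletes the C4' oxygen, leading on to α-cyclogeranate, α-ionone and the C15 salt.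
3. The 4'-oxo-β ring comes from one Robinson annulation of ethyl 3-methyl-2-oxobutanoate with ethyl vinyl ketone, which forms C1'–C2' (Michael addition) and C5'–C6' (aldol condensation).
4. Enabling feature: in the six-membered ε ring the gem-dimethyl carbon C1' is the neighbour of C6', and the methyl-bearing C5' is the neighbour of C4'. A temporary carbonyl on C4' (with C6' at ketone level) makes C1' and C5' enolate carbons and C2' and C6' acceptor carbons, a 1,5-dicarbonyl pattern C6'–C1'–C2'–C3'–C4'.
5. Ring order: the ε ring is the only ring constructed (step 1); the hydroxy-β ring is carried intact from actinol.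

Key step: step 1

Remark: (4R,6R)-actinol and the C10 trienedial are taken as purchasable carotenoid intermediates, and the E/Z mixture of each Wittig step is assumed to be equilibrated as stated in the conditions.

## Route

Step 1
Reactants: 1 ethyl 3-methyl-2-oxobutanoate; 2 pent-1-en-3-one (ethyl vinyl ketone)
Product: 5 ethyl 2,6,6-trimethyl-3-oxocyclohex-1-ene-1-carboxylate, via Michael adduct 3 (not isolated), via aldol adduct 4 (not isolated)
Conditions: DBU (10 mol %), MeCN, 0 °C → rt; then p-TsOH·H2O (30 mol %), toluene, reflux, Dean–Stark (one pot)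
Reagents that add atoms: none
Why: DBU deprotonates 1 at its only enolisable position, the isopropyl methine, and the tertiary enolate adds to the unsubstituted β-carbon of 2 (Michael addition), which makes the C1'–C2' bond and the gem-dimethyl quaternary carbon of 3. Under acid the ethyl-ketone enol of 3 attacks the strongly electrophilic α-keto-ester carbonyl (C6') in a 6-(enolexo)-exo-trig aldol closure that forms C5'–C6' and the ε-ring skeleton of 4, and β-elimination of water gives the tetrasubstituted enone 5. The closest known reaction type is the Robinson annulation of α-branched carbonyl donors with vinyl ketones, as in the isobutyraldehyde/vinyl ketone route to 4,4-dimethylcyclohexenones. No stereocentre survives the step, because the two centres that arise in 4 are erased by the dehydration, so no facial control is needed. The selectivity that is needed is regiochemical and is built into the substrates: 1 has a single α-hydrogen, only the C5' enol of 3 can reach C6' through a six-membered transition state (the C3' enol would close a four-membered ring), and attack on the ester carbonyl would need a seven-membered ring. The C4' carbonyl that drives both bond formations is absent from the target and is kept on purpose as the handle for the asymmetric reduction and the 1,3-chirality relay of steps 2 and 3.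

Step 2
Reactants: 5 ethyl 2,6,6-trimethyl-3-oxocyclohex-1-ene-1-carboxylate
Product: 6 ethyl (3S)-3-hydroxy-2,6,6-trimethylcyclohex-1-ene-1-carboxylate
Conditions: (R)-Me-CBS oxazaborolidine (20 mol %), BH3·SMe2, THF, −20 °C; MeOH quench
Reagents that add atoms: none
Why: Corey–Bakshi–Shibata reduction, in which the α-methylated alkenyl arm acts as the large group and the ring CH2 as the small one, so the (R)-catalyst should give the (S)-carbinol at C4', while the hindered conjugated ester and the tetrasubstituted alkene are not touched by borane at this temperature.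

Step 3
Reactants: 6 ethyl (3S)-3-hydroxy-2,6,6-trimethylcyclohex-1-ene-1-carboxylate
Product: 9 ethyl (1R)-2,6,6-trimethylcyclohex-2-ene-1-carboxylate, via sulfonylhydrazine 7 (not isolated), via allylic diazene 8 (not isolated)
Conditions: 2-nitrobenzenesulfonohydrazide, PPh3, DEAD, N-methylmorpholine, −30 °C → 23 °C
Reagents that add atoms: 2-nitrobenzenesulfonohydrazide (NBSH), NNS(=O)(=O)c1ccccc1[N+](=O)[O-] (its nitrogen and sulfonyl atoms are carried only by 7 and 8; the product keeps one hydrogen)
Why: Reductive 1,3-transposition of an allylic alcohol through a Mitsunobu-installed sulfonylhydrazine (Myers allylic diazene rearrangement): SN2 inversion at C4' gives 7, loss of sulfinic acid gives 8, and the concerted retro-ene loss of N2 delivers the N–H hydrogen suprafacially to C6' on the face opposite to the original hydroxyl, which sets (6'R), moves the alkene to C4'=C5' out of conjugation and removes the temporary C4' heteroatom.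

Step 4
Reactants: 9 ethyl (1R)-2,6,6-trimethylcyclohex-2-ene-1-carboxylate
Product: 10 [(1R)-2,6,6-trimethylcyclohex-2-en-1-yl]methanol
Conditions: LiAlH4, Et2O, 0 °C → rt
Reagents that add atoms: none
Why: Hydride reduction of a hindered ester; the C6' hydrogen sits next to a quaternary carbon and should not be removed under these non-equilibrating conditions.

Step 5
Reactants: 10 [(1R)-2,6,6-trimethylcyclohex-2-en-1-yl]methanol
Product: 11 (1R)-2,6,6-trimethylcyclohex-2-ene-1-carbaldehyde
Conditions: Dess–Martin periodinane, NaHCO3, CH2Cl2, 0 °C; used at once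
Reagents that add atoms: none
Why: Dess–Martin oxidation under buffered, non-basic conditions should keep the epimerisable β,γ-unsaturated aldehyde from isomerising to the conjugated isomer.

Step 6
Reactants: 11 (1R)-2,6,6-trimethylcyclohex-2-ene-1-carbaldehyde; 12 dimethyl (2-oxopropyl)phosphonate
Product: 13 (3E)-4-[(1R)-2,6,6-trimethylcyclohex-2-en-1-yl]but-3-en-2-one
Conditions: LiCl, i-Pr2NEt, MeCN, 23 °C
Reagents that add atoms: none
Why: Horner–Wadsworth–Emmons olefination under Masamune–Roush conditions (weak amine base, lithium chelation) should give the (E)-enone without epimerising C6' or moving the ring alkene into conjugation.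

Step 7
Reactants: 13 (3E)-4-[(1R)-2,6,6-trimethylcyclohex-2-en-1-yl]but-3-en-2-one; 14 vinylmagnesium bromide
Product: 15 (1E)-3-methyl-1-[(1R)-2,6,6-trimethylcyclohex-2-en-1-yl]penta-1,4-dien-3-ol (both carbinol epimers)
Conditions: THF, −20 °C → 0 °C; aq. NH4Cl
Reagents that add atoms: none
Why: 1,2-Addition of a vinyl Grignard reagent to the enone carbonyl gives the tertiary bis-allylic alcohol, whose new carbinol centre is lost in the next step and so needs no control.

Step 8
Reactants: 15 (1E)-3-methyl-1-[(1R)-2,6,6-trimethylcyclohex-2-en-1-yl]penta-1,4-dien-3-ol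
Product: 16 [(2E,4E)-3-methyl-5-[(1R)-2,6,6-trimethylcyclohex-2-en-1-yl]penta-2,4-dien-1-yl]triphenylphosphonium bromide
Conditions: PPh3·HBr, MeOH, rt
Reagents that add atoms: triphenylphosphine hydrobromide, [Br-].[PH+](c1ccccc1)(c1ccccc1)c1ccccc1
Why: Acid-mediated ionisation to the pentadienyl cation and capture by triphenylphosphine at the unhindered terminus (the standard vinyl-carbinol to Wittig-salt conversion with allylic transposition) should give the conjugated (E,E)-salt under thermodynamic control, and the mild acid at room temperature should leave the doubly allylic C6'–H in place.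

Step 9
Reactants: 16 the ε-C15 phosphonium bromide; 17 (2E,4E,6E)-2,7-dimethylocta-2,4,6-trienedial (used in excess)
Product: 19 (2E,4E,6E,8E,10E,12E)-2,7,11-trimethyl-13-[(1R)-2,6,6-trimethylcyclohex-2-en-1-yl]trideca-2,4,6,8,10,12-hexaenal, via phosphonium ylide 18 (not isolated)
Conditions: NaOMe, MeOH/CH2Cl2, 0 °C → rt; then I2 (cat.), heptane, rt, light
Reagents that add atoms: none
Why: Wittig olefination of one aldehyde group of the symmetrical dialdehyde forms C11'=C12', and iodine-catalysed equilibration should convert the E/Z mixture into the all-E aldehyde, which is safe at this stage because no enyne is present yet.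

Step 10
Reactants: 20 (4R,6R)-4-hydroxy-2,2,6-trimethylcyclohexan-1-one (actinol)
Product: 21 (4R,6R)-4-[(tert-butyldimethylsilyl)oxy]-2,2,6-trimethylcyclohexan-1-one
Conditions: TBSCl, imidazole, DMF, rt
Reagents that add atoms: tert-butyldimethylsilyl chloride (TBSCl), CC(C)(C)[Si](C)(C)Cl
Why: Imidazole-promoted silylation protects the secondary alcohol against the strong base of the next step.

Step 11
Reactants: 21 (4R,6R)-4-[(tert-butyldimethylsilyl)oxy]-2,2,6-trimethylcyclohexan-1-one
Product: 23 (4R)-4-[(tert-butyldimethylsilyl)oxy]-2,6,6-trimethylcyclohex-1-en-1-yl trifluoromethanesulfonate, via lithium enolate 22 (not isolated)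
Conditions: LDA, THF, −78 °C → 0 °C; then PhNTf2, −78 °C → rt
Reagents that add atoms: N-phenylbis(trifluoromethanesulfonimide), O=S(=O)(N(c1ccccc1)S(=O)(=O)C(F)(F)F)C(F)(F)F
Why: Enolate O-sulfonylation: the ketone has a single α-hydrogen (the other α-carbon is quaternary), so only the tetrasubstituted enolate can form and its triflation fixes the ring C5=C6 alkene, erasing the methyl-bearing stereocentre on purpose while the carbinol centre is untouched.

Step 12
Reactants: 23 the enol triflate; 24 (2E)-3-methylpent-2-en-4-yn-1-ol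
Product: 25 (2E)-5-[(4R)-4-[(tert-butyldimethylsilyl)oxy]-2,6,6-trimethylcyclohex-1-en-1-yl]-3-methylpent-2-en-4-yn-1-ol
Conditions: Pd(PPh3)4 (5 mol %), CuI (copper iodide, 10 mol %), Et3N, DMF, rt
Reagents that add atoms: none
Why: Sonogashira coupling of the enol triflate with the terminal alkyne forms C6–C7 and brings in the C9=C10 alkene with its (E) geometry already fixed; the free allylic alcohol and the silyl ether are tolerated.

Step 13
Reactants: 25 the silyl-protected enynol
Product: 26 (2E)-5-[(4R)-4-hydroxy-2,6,6-trimethylcyclohex-1-en-1-yl]-3-methylpent-2-en-4-yn-1-ol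
Conditions: TBAF, THF, 0 °C → rt
Reagents that add atoms: none
Why: Fluoride-induced cleavage of the silyl ether leaves the enyne and both alcohols intact.

Step 14
Reactants: 26 the enyne diol
Product: 27 [(2E)-5-[(4R)-4-hydroxy-2,6,6-trimethylcyclohex-1-en-1-yl]-3-methylpent-2-en-4-yn-1-yl]triphenylphosphonium bromide
Conditions: PPh3·HBr, MeOH/CH2Cl2, rt
Reagents that add atoms: triphenylphosphine hydrobromide, [Br-].[PH+](c1ccccc1)(c1ccccc1)c1ccccc1
Why: Only the primary allylic alcohol is activated by protonation and displaced by bromide/phosphine, so the phosphonium salt should form while the non-activated secondary ring alcohol stays free.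

Step 15
Reactants: 27 the acetylenic C15 phosphonium bromide; 19 the C25 aldehyde
Product: 29 (3R,6'R)-7,8-didehydro-β,ε-caroten-3-ol (all-E crocoxanthin), via phosphonium ylide 28 (not isolated)
Conditions: NaOMe, MeOH/CH2Cl2, 0 °C → rt, dark, argon; then reflux in EtOAc; crystallisation of the all-E isomer
Reagents that add atoms: none
Why: Wittig olefination forms C11=C12 and completes the C40 skeleton; the hindered (11Z) isomer should isomerise thermally to (11E), and iodine is avoided because it would equilibrate the enyne-flanked C9=C10 bond toward (9Z).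

## Compound list

1 | ethyl 3-methyl-2-oxobutanoate | CCOC(=O)C(=O)C(C)C | starting material
2 | pent-1-en-3-one (ethyl vinyl ketone) | CCC(=O)C=C | starting material
3 | ethyl 3,3-dimethyl-2,6-dioxooctanoate (Michael adduct) | CCOC(=O)C(=O)C(C)(C)CCC(=O)CC | intermediate
4 | ethyl 1-hydroxy-2,6,6-trimethyl-3-oxocyclohexane-1-carboxylate (aldol adduct, mixture of diastereomers) | CCOC(=O)C1(O)C(C)C(=O)CCC1(C)C | intermediate
5 | ethyl 2,6,6-trimethyl-3-oxocyclohex-1-ene-1-carboxylate | CCOC(=O)C1=C(C)C(=O)CCC1(C)C | intermediate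
6 | ethyl (3S)-3-hydroxy-2,6,6-trimethylcyclohex-1-ene-1-carboxylate | CCOC(=O)C1=C(C)[C@@H](O)CCC1(C)C | intermediate
7 | ethyl (3R)-2,6,6-trimethyl-3-[1-(2-nitrophenylsulfonyl)hydrazinyl]cyclohex-1-ene-1-carboxylate | CCOC(=O)C1=C(C)[C@H](N(N)S(=O)(=O)c2ccccc2[N+](=O)[O-])CCC1(C)C | intermediate
8 | ethyl (3R)-3-diazenyl-2,6,6-trimethylcyclohex-1-ene-1-carboxylate | CCOC(=O)C1=C(C)[C@H](N=N)CCC1(C)C | intermediate
9 | ethyl (1R)-2,6,6-trimethylcyclohex-2-ene-1-carboxylate | CCOC(=O)[C@H]1C(C)=CCCC1(C)C | intermediate
10 | [(1R)-2,6,6-trimethylcyclohex-2-en-1-yl]methanol | OC[C@H]1C(C)=CCCC1(C)C | intermediate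
11 | (1R)-2,6,6-trimethylcyclohex-2-ene-1-carbaldehyde | O=C[C@H]1C(C)=CCCC1(C)C | intermediate
12 | dimethyl (2-oxopropyl)phosphonate | CC(=O)CP(=O)(OC)OC | starting material
13 | (3E)-4-[(1R)-2,6,6-trimethylcyclohex-2-en-1-yl]but-3-en-2-one ((R)-α-ionone) | CC(=O)/C=C/[C@H]1C(C)=CCCC1(C)C | intermediate
14 | vinylmagnesium bromide | C=C[Mg]Br | starting material
15 | (1E)-3-methyl-1-[(1R)-2,6,6-trimethylcyclohex-2-en-1-yl]penta-1,4-dien-3-ol (both carbinol epimers) | C=CC(C)(O)/C=C/[C@H]1C(C)=CCCC1(C)C | intermediate
16 | [(2E,4E)-3-methyl-5-[(1R)-2,6,6-trimethylcyclohex-2-en-1-yl]penta-2,4-dien-1-yl]triphenylphosphonium bromide | [Br-].C/C(=C\C[P+](c1ccccc1)(c1ccccc1)c1ccccc1)/C=C/[C@H]1C(C)=CCCC1(C)C | intermediate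
17 | (2E,4E,6E)-2,7-dimethylocta-2,4,6-trienedial | O=C/C(C)=C/C=C/C=C(\C)C=O | starting material
18 | ylide of 16 | C/C(=C\[CH-][P+](c1ccccc1)(c1ccccc1)c1ccccc1)/C=C/[C@H]1C(C)=CCCC1(C)C | intermediate
19 | (2E,4E,6E,8E,10E,12E)-2,7,11-trimethyl-13-[(1R)-2,6,6-trimethylcyclohex-2-en-1-yl]trideca-2,4,6,8,10,12-hexaenal | CC1=CCCC(C)(C)[C@H]1/C=C/C(C)=C/C=C/C(C)=C/C=C/C=C(C)/C=O | intermediate
20 | (4R,6R)-4-hydroxy-2,2,6-trimethylcyclohexan-1-one (actinol) | O=C1C(C)(C)C[C@H](O)C[C@H]1C | starting material
21 | (4R,6R)-4-[(tert-butyldimethylsilyl)oxy]-2,2,6-trimethylcyclohexan-1-one | O=C1C(C)(C)C[C@H](O[Si](C)(C)C(C)(C)C)C[C@H]1C | intermediate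
22 | lithium (4R)-4-[(tert-butyldimethylsilyl)oxy]-2,6,6-trimethylcyclohex-1-en-1-olate | [Li+].[O-]C1=C(C)C[C@@H](O[Si](C)(C)C(C)(C)C)CC1(C)C | intermediate
23 | (4R)-4-[(tert-butyldimethylsilyl)oxy]-2,6,6-trimethylcyclohex-1-en-1-yl trifluoromethanesulfonate | FC(F)(F)S(=O)(=O)OC1=C(C)C[C@@H](O[Si](C)(C)C(C)(C)C)CC1(C)C | intermediate
24 | (2E)-3-methylpent-2-en-4-yn-1-ol | C#C/C(C)=C/CO | starting material
25 | (2E)-5-[(4R)-4-[(tert-butyldimethylsilyl)oxy]-2,6,6-trimethylcyclohex-1-en-1-yl]-3-methylpent-2-en-4-yn-1-ol | OC/C=C(\C)C#CC1=C(C)C[C@@H](O[Si](C)(C)C(C)(C)C)CC1(C)C | intermediate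
26 | (2E)-5-[(4R)-4-hydroxy-2,6,6-trimethylcyclohex-1-en-1-yl]-3-methylpent-2-en-4-yn-1-ol | OC/C=C(\C)C#CC1=C(C)C[C@@H](O)CC1(C)C | intermediate
27 | [(2E)-5-[(4R)-4-hydroxy-2,6,6-trimethylcyclohex-1-en-1-yl]-3-methylpent-2-en-4-yn-1-yl]triphenylphosphonium bromide | [Br-].C(/C=C(\C)C#CC1=C(C)C[C@@H](O)CC1(C)C)[P+](c1ccccc1)(c1ccccc1)c1ccccc1 | intermediate
28 | ylide of 27 | [CH-](/C=C(\C)C#CC1=C(C)C[C@@H](O)CC1(C)C)[P+](c1ccccc1)(c1ccccc1)c1ccccc1 | intermediate
29 | (3R,6'R)-7,8-didehydro-β,ε-caroten-3-ol (crocoxanthin) | CC1=CCCC(C)(C)[C@H]1/C=C/C(C)=C/C=C/C(C)=C/C=C/C=C(C)/C=C/C=C(\C)C#CC1=C(C)C[C@@H](O)CC1(C)C | target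

## Step count and risks

Total step count: 15 (steps 1–9 for the ε branch up to the C25 aldehyde, steps 10–14 for the acetylenic branch, step 15 for the union).
Longest linear sequence: 10 steps (steps 1–9, then step 15).

The three steps most likely to fail:

Step 1. The conjugate addition that creates the quaternary carbon may be slow, so that polymerisation of the vinyl ketone or incomplete ring closure and dehydration takes over. The fallback sets out from 1 and comes back to the route at 5, making the two bonds in two known operations. Compound 1 is silylated (TMSCl, Et3N, NaI, MeCN) to the silyl enol ether ethyl 3-methyl-2-[(trimethylsilyl)oxy]but-2-enoate F1. F1 is added to 2 under TiCl4 (CH2Cl2, −78 °C; Mukaiyama–Michael addition) to give 3 as an isolated compound. Compound 3 is then cyclised and dehydrated separately (pyrrolidine/AcOH or TsOH, toluene, reflux) to 5.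

Step 3. The Mitsunobu displacement at the hindered allylic carbinol may fail or be diverted into elimination to a diene or SN2' attack, which would erode the chirality relay from C4' to C6'. The fallback sets out from 6 and comes back at 9. Compound 6 is formylated (acetic formic anhydride, pyridine) to the allylic formate ethyl (3S)-3-(formyloxy)-2,6,6-trimethylcyclohex-1-ene-1-carboxylate F2. F2 is submitted to palladium-catalysed formate hydrogenolysis (Pd(OAc)2, n-Bu3P, dioxane, rt → 60 °C). Ionisation with inversion, loss of CO2 to a palladium hydride and hydride delivery from the metal face to the more substituted allyl terminus C6' should give the same (R)-configured 9 with the alkene at C4'=C5'.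

Step 15. The C9=C10 geometry may scramble through the delocalised ylide, and the new C11=C12 bond may form with low E-selectivity, with no iodine-catalysed correction available for an enyne polyene. The fallback sets out from 26 and 19 and comes back at 29 with reversed polarity. Compound 26 is oxidised (MnO2, CH2Cl2) to the enynal (2E)-5-[(4R)-4-hydroxy-2,6,6-trimethylcyclohex-1-en-1-yl]-3-methylpent-2-en-4-ynal F3, whose C9=C10 bond never passes through an ylide. Compound 19 is reduced (NaBH4, EtOH) to the C25 alcohol (2E,4E,6E,8E,10E,12E)-2,7,11-trimethyl-13-[(1R)-2,6,6-trimethylcyclohex-2-en-1-yl]trideca-2,4,6,8,10,12-hexaen-1-ol F4. F4 is converted (PPh3·HBr, MeOH) into the C25 salt [(2E,4E,6E,8E,10E,12E)-2,7,11-trimethyl-13-[(1R)-2,6,6-trimethylcyclohex-2-en-1-yl]trideca-2,4,6,8,10,12-hexaen-1-yl]triphenylphosphonium bromide F5. Wittig reaction of F5 with F3 (NaOMe, MeOH/CH2Cl2), followed by thermal equilibration, gives 29.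

Further compounds
F1 | step 1 | ethyl 3-methyl-2-[(trimethylsilyl)oxy]but-2-enoate | CCOC(=O)C(O[Si](C)(C)C)=C(C)C
F2 | step 3 | ethyl (3S)-3-(formyloxy)-2,6,6-trimethylcyclohex-1-ene-1-carboxylate | CCOC(=O)C1=C(C)[C@@H](OC=O)CCC1(C)C
F3 | step 15 | (2E)-5-[(4R)-4-hydroxy-2,6,6-trimethylcyclohex-1-en-1-yl]-3-methylpent-2-en-4-ynal | O=C/C=C(\C)C#CC1=C(C)C[C@@H](O)CC1(C)C
F4 | step 15 | (2E,4E,6E,8E,10E,12E)-2,7,11-trimethyl-13-[(1R)-2,6,6-trimethylcyclohex-2-en-1-yl]trideca-2,4,6,8,10,12-hexaen-1-ol | CC1=CCCC(C)(C)[C@H]1/C=C/C(C)=C/C=C/C(C)=C/C=C/C=C(C)/CO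
F5 | step 15 | [(2E,4E,6E,8E,10E,12E)-2,7,11-trimethyl-13-[(1R)-2,6,6-trimethylcyclohex-2-en-1-yl]trideca-2,4,6,8,10,12-hexaen-1-yl]triphenylphosphonium bromide | [Br-].CC1=CCCC(C)(C)[C@H]1/C=C/C(C)=C/C=C/C(C)=C/C=C/C=C(C)/C[P+](c1ccccc1)(c1ccccc1)c1ccccc1
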